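Labdane numbering is used (decalin C1–C10, side chain C11–C16, C17 on C8, C18/C19 on C4, C20 on C10).

**Plan**
- Enabling feature: ring B is a cyclohexene whose C8=C9 double bond flanks the quaternary ring-fusion carbon C10, with oxygen on C6. This is the retron of a Diels–Alder reaction between a diene C7=C8–C9=C10 and a dienophile C5=C6, tethered by C1–C4 of ring A.
- Retrosynthesis: remove acetates and silyl groups; cut C7–O (enolate hydroxylation) and C6–O (ketone from a nitro group); then cut C5–C10 and C6–C7 together (intramolecular Diels–Alder of an (E)-1-nitro-1,7,9-decatriene). The chain is then cut at C5=C6 (Henry), C8–C9 (Suzuki), C10–CH3/C9–B (alkyne methylboration), C3–C4 (nitrile anion/epoxide) and C1–C10 (acetylide/epichlorohydrin).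
- Forward: the acyclic chain is joined from a geranyl acetate-derived enyne, (R)-epichlorohydrin, isobutyronitrile, MeI, 2-bromopropene and nitromethane. Rings A and B arise together in the cycloaddition; ring B is then oxygenated at C6 and C7.
- Stereochemistry: C2 from (R)-epichlorohydrin; C10 and C5 from the cycloaddition under control of C2; C7 by α-face enolate hydroxylation; C6 by α-face hydride addition; 13E from geranyl acetate; diene geometry from syn-methylboration.

Key step: step 11

**Route**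

Step 1
Reactants: 1 geranyl acetate
Product: 2 (2E)-3-methyl-6-oxohex-2-en-1-yl acetate
Conditions: O3 (1.0 equiv), CH2Cl2, pyridine, −78 °C; then Me2S, −78 °C → rt
Reagents that add atoms: ozone, [O-][O+]=O
Why: Chemoselective ozonolysis: the electron-rich 6,7-alkene should react much faster than the 2,3-alkene deactivated by the allylic acetate, and the 2E geometry is untouched.

Step 2
Reactants: 2 (2E)-3-methyl-6-oxohex-2-en-1-yl acetate
Product: 3 (2E)-3-methylhept-2-en-6-yn-1-ol
Conditions: dimethyl (1-diazo-2-oxopropyl)phosphonate, K2CO3, MeOH, 0 °C → rt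
Reagents that add atoms: Ohira–Bestmann reagent, COP(=O)(OC)C(=[N+]=[N-])C(C)=O
Why: Ohira–Bestmann (Seyferth–Gilbert) homologation should turn the aldehyde into the terminal alkyne, while K2CO3/MeOH methanolyses the acetate in the same flask.

Step 3
Reactants: 3 (2E)-3-methylhept-2-en-6-yn-1-ol
Product: 4 tert-butyl{[(2E)-3-methylhept-2-en-6-yn-1-yl]oxy}diphenylsilane
Conditions: TBDPSCl, imidazole, CH2Cl2, rt
Reagents that add atoms: TBDPSCl, CC(C)(C)[Si](Cl)(c1ccccc1)c1ccccc1
Why: Routine silylation of a primary alcohol gives an ether that should survive organolithium, hydride and basic steps and come off last with fluoride.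

Step 4
Reactants: 4 tert-butyl{[(2E)-3-methylhept-2-en-6-yn-1-yl]oxy}diphenylsilane; 5 (R)-epichlorohydrin
Product: 6 (2R,8E)-10-[(tert-butyldiphenylsilyl)oxy]-1-chloro-8-methyldec-8-en-4-yn-2-ol
Conditions: n-BuLi, THF, −78 °C; BF3·OEt2; then 5, −78 °C
Reagents that add atoms: none
Why: BF3-promoted alkynylation of the epoxide should occur only at the unsubstituted epoxide carbon (SN2), so the C–O stereocentre of 5 becomes C2 unchanged and the chloride is kept.

Step 5
Reactants: 6 (2R,8E)-10-[(tert-butyldiphenylsilyl)oxy]-1-chloro-8-methyldec-8-en-4-yn-2-ol; 7 isobutyronitrile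
Product: 9 (4R,10E)-12-[(tert-butyldiphenylsilyl)oxy]-4-hydroxy-2,2,10-trimethyldodec-10-en-6-ynenitrile, via epoxide 8 (not isolated)
Conditions: 7 and LDA (2.5 equiv each), THF, −78 °C; then 6, DMPU, −78 °C → rt
Reagents that add atoms: none
Why: The alkoxide should close to the terminal epoxide (intramolecular Williamson) and lithiated isobutyronitrile should open it at CH2 (SN2), forming the quaternary C4; neither event touches the stereocentre.

Step 6
Reactants: 9 (4R,10E)-12-[(tert-butyldiphenylsilyl)oxy]-4-hydroxy-2,2,10-trimethyldodec-10-en-6-ynenitrile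
Product: 10 (4R,10E)-4-[(tert-butyldimethylsilyl)oxy]-12-[(tert-butyldiphenylsilyl)oxy]-2,2,10-trimethyldodec-10-en-6-ynenitrile
Conditions: TBSCl, imidazole, DMF, rt
Reagents that add atoms: TBSCl, CC(C)(C)[Si](C)(C)Cl
Why: Silylation of the secondary alcohol prevents lactol formation at the later aldehyde stage and gives a group removable in the presence of the TBDPS ether.

Step 7
Reactants: 10 (4R,10E)-4-[(tert-butyldimethylsilyl)oxy]-12-[(tert-butyldiphenylsilyl)oxy]-2,2,10-trimethyldodec-10-en-6-ynenitrile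
Product: 11 (4R,6Z,10E)-4-[(tert-butyldimethylsilyl)oxy]-12-[(tert-butyldiphenylsilyl)oxy]-2,2,6,10-tetramethyl-7-(4,4,5,5-tetramethyl-1,3,2-dioxaborolan-2-yl)dodeca-6,10-dienenitrile
Conditions: CuCl (10 mol%), Xantphos (10 mol%), NaOtBu (1.5 equiv), B2pin2, MeI, THF, rt
Reagents that add atoms: bis(pinacolato)diboron, CC1(C)OB(OC1(C)C)B1OC(C)(C)C(C)(C)O1; methyl iodide, CI
Why: Copper-catalysed formal methylboration (syn borylcupration, then methylation of the alkenylcopper) fixes CH3 on C10 cis to boron on C9; boron should go to C9, the alkyne carbon remote from and less hindered than the one flanked by the silyloxy-bearing branch, whose inductive effect also favours copper at C10.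

Step 8
Reactants: 11 the (6Z)-alkenyl boronate; 12 2-bromopropene
Product: 13 (4R,6E,10E)-4-[(tert-butyldimethylsilyl)oxy]-12-[(tert-butyldiphenylsilyl)oxy]-2,2,6,10-tetramethyl-7-(prop-1-en-2-yl)dodeca-6,10-dienenitrile
Conditions: Pd(OAc)2/SPhos (5 mol%), K3PO4, THF/H2O, 60 °C
Reagents that add atoms: none
Why: Suzuki–Miyaura coupling proceeds with retention at the alkenyl boronate, so the diene should carry the C10 methyl cis to the isopropenyl group and the tether carbon C1 trans to it.

Step 9
Reactants: 13 the diene nitrile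
Product: 14 (4R,6E,10E)-4-[(tert-butyldimethylsilyl)oxy]-12-[(tert-butyldiphenylsilyl)oxy]-2,2,6,10-tetramethyl-7-(prop-1-en-2-yl)dodeca-6,10-dienal
Conditions: DIBAL-H, toluene, −78 °C; then aq. Rochelle salt, dilute tartaric acid
Reagents that add atoms: water, O
Why: Half-reduction of the tertiary nitrile to the aldimine and hydrolysis should give the non-enolisable neopentyl aldehyde without touching the alkenes or silyl ethers.

Step 10
Reactants: 14 the dienal; 15 nitromethane
Product: 17 (1E,5S,7E,11E)-5-[(tert-butyldimethylsilyl)oxy]-13-[(tert-butyldiphenylsilyl)oxy]-3,3,7,11-tetramethyl-1-nitro-8-(prop-1-en-2-yl)trideca-1,7,11-triene, via nitro-aldol 16 (not isolated)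
Conditions: 15 (10 equiv), tetramethylguanidine (10 mol%), THF, 0 °C → rt; concentrate; MsCl, Et3N, CH2Cl2, −20 → 0 °C; used at once
Reagents that add atoms: none
Why: Henry addition to the non-enolisable aldehyde followed by mesylation and E1cB elimination should give the thermodynamically preferred (E)-nitroalkene.

Step 11
Reactants: 17 the (E)-nitro-triene
Product: 18 2α-(tert-butyldimethylsilyloxy)-15-(tert-butyldiphenylsilyloxy)-6α-nitrolabda-8,13E-diene
Conditions: toluene (5 mM), BHT (cat.), Ar, 80 → 110 °C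
Reagents that add atoms: none
Why: Thermal, concerted but asynchronous intramolecular [4+2] cycloaddition between the nitro-activated (E)-alkene C5=C6 and the 2,3,4,4-tetrasubstituted diene C7=C8–C9=C10; the closest known reaction type is the intramolecular Diels–Alder reaction of (E)-1-nitro-1,7,9-decatrienes to trans-fused nitro-decalins under mild heating. Ring A (C10–C1–C2–C3–C4–C5) is closed by the C5–C10 bond, formally a 6-exo attack of the diene terminus C10 on the nitroalkene β-carbon C5, and ring B (C5–C6–C7–C8–C9–C10) is closed by that bond together with C6–C7 in the six-membered pericyclic array, leaving C8=C9. C10 is set relative to C2 by a chair-like tether in which the C2 silyloxy group must be equatorial, because an axial one would be syn-axial to both the axial C4 methyl and the C10 methyl, which should give 10β-CH3 with 2α-O. C5 is set by the tether-exo, nitro-endo transition state preferred by (E)-nitroalkenes, giving the trans ring fusion (5α-H), and the E geometry is transferred suprafacially to 6α-NO2 (erased later). The step needs trans over cis fusion, one π-face, and cycloaddition faster than [1,5]-hydrogen shift from the Z-methyl of the diene; the nitro group (reaction at or below 110 °C), the gem-dimethyl group (reactive rotamer) and the C2 stereocentre should secure these. The isolated trisubstituted side-chain alkene is remote and unactivated and should not compete.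

Step 12
Reactants: 18 the 6α-nitro adduct
Product: 19 2α-(tert-butyldimethylsilyloxy)-15-(tert-butyldiphenylsilyloxy)labda-8,13E-dien-6-one
Conditions: NaOMe, MeOH, rt; then aq. TiCl3, NH4OAc (pH 5–6), THF/H2O, 0 °C → rt
Reagents that add atoms: water, O
Why: TiCl3-mediated Nef reaction: the nitronate is reduced to the imine and hydrolysed to the ketone under buffered conditions that should leave the β,γ-double bond and both silyl ethers in place.

Step 13
Reactants: 19 the 6-ketone
Product: 20 2α-(tert-butyldimethylsilyloxy)-15-(tert-butyldiphenylsilyloxy)-7α-hydroxylabda-8,13E-dien-6-one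
Conditions: KHMDS (1.1 equiv), THF, −78 °C; then 2-(phenylsulfonyl)-3-phenyloxaziridine, −78 °C; aq. NH4Cl
Reagents that add atoms: Davis oxaziridine, O=S(=O)(c1ccccc1)N1OC1c1ccccc1
Why: Kinetic deprotonation should occur at the doubly activated C7 (not the hindered tertiary C5–H) and the dienolate should take oxygen at its α-carbon C7 from the α face, opposite the axial C10 and C4 methyl groups, giving 7α-OH with C8=C9 restored (enolate hydroxylation with a sulfonyloxaziridine).

Step 14
Reactants: 20 the 7α-hydroxy ketone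
Product: 21 2α-(tert-butyldimethylsilyloxy)-15-(tert-butyldiphenylsilyloxy)labda-8,13E-diene-6β,7α-diol
Conditions: NaBH4, CeCl3·7H2O, MeOH/THF, −78 → −40 °C
Reagents that add atoms: none
Why: Luche-type hydride addition should come from the α face because the β face of C6 is blocked by the syn-axial C10 and C4 methyl groups, giving the axial 6β-alcohol trans to 7α-OH before any α-ketol shift can occur.

Step 15
Reactants: 21 the 6β,7α-diol
Product: 22 15-(tert-butyldiphenylsilyloxy)labda-8,13E-diene-2α,6β,7α-triol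
Conditions: HF·pyridine, pyridine, THF, 0 °C → rt
Reagents that add atoms: none
Why: Buffered acidic fluoride should cleave the secondary TBS ether selectively, the primary TBDPS ether being far more robust under these conditions, without ionising the allylic 7-alcohol.

Step 16
Reactants: 22 the triol
Product: 23 2α,6β,7α-triacetoxy-15-(tert-butyldiphenylsilyloxy)labda-8,13E-diene
Conditions: Ac2O, DMAP, Et3N, CH2Cl2, rt → 40 °C
Reagents that add atoms: acetic anhydride, CC(=O)OC(C)=O
Why: DMAP-catalysed acylation should esterify all three secondary alcohols, the hindered axial 6β-OH last and with retention since no C–O bond is broken.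

Step 17
Reactants: 23 the silylated triacetate
Product: 24 2α,6β,7α-triacetoxylabda-8,13E-dien-15-ol, (2S,5S,6S,7S,10S)
Conditions: TBAF, AcOH, THF, 0 °C → rt
Reagents that add atoms: none
Why: Fluoride desilylation buffered with acetic acid should free the primary allylic alcohol without acetate hydrolysis or migration.

**Compound list**

1 | geranyl acetate | CC(C)=CCC/C(C)=C/COC(C)=O | starting material
2 | (2E)-3-methyl-6-oxohex-2-en-1-yl acetate | O=CCC/C(C)=C/COC(C)=O | intermediate
3 | (2E)-3-methylhept-2-en-6-yn-1-ol | C#CCC/C(C)=C/CO | intermediate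
4 | tert-butyl{[(2E)-3-methylhept-2-en-6-yn-1-yl]oxy}diphenylsilane | C#CCC/C(C)=C/CO[Si](c1ccccc1)(c1ccccc1)C(C)(C)C | intermediate
5 | (R)-epichlorohydrin | ClC[C@H]1CO1 | starting material
6 | (2R,8E)-10-[(tert-butyldiphenylsilyl)oxy]-1-chloro-8-methyldec-8-en-4-yn-2-ol | O[C@H](CC#CCC/C(C)=C/CO[Si](c1ccccc1)(c1ccccc1)C(C)(C)C)CCl | intermediate
7 | isobutyronitrile | CC(C)C#N | starting material
8 | tert-butyl({(2E)-3-methyl-8-[(2R)-oxiran-2-yl]oct-2-en-6-yn-1-yl}oxy)diphenylsilane (not isolated) | C(C#CCC/C(C)=C/CO[Si](c1ccccc1)(c1ccccc1)C(C)(C)C)[C@@H]1CO1 | intermediate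
9 | (4R,10E)-12-[(tert-butyldiphenylsilyl)oxy]-4-hydroxy-2,2,10-trimethyldodec-10-en-6-ynenitrile | O[C@H](CC#CCC/C(C)=C/CO[Si](c1ccccc1)(c1ccccc1)C(C)(C)C)CC(C)(C)C#N | intermediate
10 | (4R,10E)-4-[(tert-butyldimethylsilyl)oxy]-12-[(tert-butyldiphenylsilyl)oxy]-2,2,10-trimethyldodec-10-en-6-ynenitrile | CC(C)(C)[Si](C)(C)O[C@H](CC#CCC/C(C)=C/CO[Si](c1ccccc1)(c1ccccc1)C(C)(C)C)CC(C)(C)C#N | intermediate
11 | (4R,6Z,10E)-4-[(tert-butyldimethylsilyl)oxy]-12-[(tert-butyldiphenylsilyl)oxy]-2,2,6,10-tetramethyl-7-(4,4,5,5-tetramethyl-1,3,2-dioxaborolan-2-yl)dodeca-6,10-dienenitrile | CC(C)(C)[Si](C)(C)O[C@H](C/C(C)=C(\CC/C(C)=C/CO[Si](c1ccccc1)(c1ccccc1)C(C)(C)C)B1OC(C)(C)C(C)(C)O1)CC(C)(C)C#N | intermediate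
12 | 2-bromopropene | CC(Br)=C | starting material
13 | (4R,6E,10E)-4-[(tert-butyldimethylsilyl)oxy]-12-[(tert-butyldiphenylsilyl)oxy]-2,2,6,10-tetramethyl-7-(prop-1-en-2-yl)dodeca-6,10-dienenitrile | CC(C)(C)[Si](C)(C)O[C@H](C/C(C)=C(\CC/C(C)=C/CO[Si](c1ccccc1)(c1ccccc1)C(C)(C)C)C(C)=C)CC(C)(C)C#N | intermediate
14 | (4R,6E,10E)-4-[(tert-butyldimethylsilyl)oxy]-12-[(tert-butyldiphenylsilyl)oxy]-2,2,6,10-tetramethyl-7-(prop-1-en-2-yl)dodeca-6,10-dienal | CC(C)(C)[Si](C)(C)O[C@H](C/C(C)=C(\CC/C(C)=C/CO[Si](c1ccccc1)(c1ccccc1)C(C)(C)C)C(C)=C)CC(C)(C)C=O | intermediate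
15 | nitromethane | C[N+](=O)[O-] | starting material
16 | (5R,7E,11E)-5-[(tert-butyldimethylsilyl)oxy]-13-[(tert-butyldiphenylsilyl)oxy]-3,3,7,11-tetramethyl-1-nitro-8-(prop-1-en-2-yl)trideca-7,11-dien-2-ol, both C2 epimers (not isolated) | CC(C)(C)[Si](C)(C)O[C@H](C/C(C)=C(\CC/C(C)=C/CO[Si](c1ccccc1)(c1ccccc1)C(C)(C)C)C(C)=C)CC(C)(C)C(O)C[N+](=O)[O-] | intermediate
17 | (1E,5S,7E,11E)-5-[(tert-butyldimethylsilyl)oxy]-13-[(tert-butyldiphenylsilyl)oxy]-3,3,7,11-tetramethyl-1-nitro-8-(prop-1-en-2-yl)trideca-1,7,11-triene | CC(C)(C)[Si](C)(C)O[C@H](C/C(C)=C(\CC/C(C)=C/CO[Si](c1ccccc1)(c1ccccc1)C(C)(C)C)C(C)=C)CC(C)(C)/C=C/[N+](=O)[O-] | intermediate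
18 | 2α-(tert-butyldimethylsilyloxy)-15-(tert-butyldiphenylsilyloxy)-6α-nitrolabda-8,13E-diene (5α-H, 10β-CH3) | CC(C)(C)[Si](C)(C)O[C@H]1CC(C)(C)[C@@H]2[C@@H]([N+](=O)[O-])CC(C)=C(CC/C(C)=C/CO[Si](c3ccccc3)(c3ccccc3)C(C)(C)C)[C@@]2(C)C1 | intermediate
19 | 2α-(tert-butyldimethylsilyloxy)-15-(tert-butyldiphenylsilyloxy)labda-8,13E-dien-6-one | CC(C)(C)[Si](C)(C)O[C@H]1CC(C)(C)[C@@H]2C(=O)CC(C)=C(CC/C(C)=C/CO[Si](c3ccccc3)(c3ccccc3)C(C)(C)C)[C@@]2(C)C1 | intermediate
20 | 2α-(tert-butyldimethylsilyloxy)-15-(tert-butyldiphenylsilyloxy)-7α-hydroxylabda-8,13E-dien-6-one | CC(C)(C)[Si](C)(C)O[C@H]1CC(C)(C)[C@@H]2C(=O)[C@@H](O)C(C)=C(CC/C(C)=C/CO[Si](c3ccccc3)(c3ccccc3)C(C)(C)C)[C@@]2(C)C1 | intermediate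
21 | 2α-(tert-butyldimethylsilyloxy)-15-(tert-butyldiphenylsilyloxy)labda-8,13E-diene-6β,7α-diol | CC(C)(C)[Si](C)(C)O[C@H]1CC(C)(C)[C@@H]2[C@H](O)[C@@H](O)C(C)=C(CC/C(C)=C/CO[Si](c3ccccc3)(c3ccccc3)C(C)(C)C)[C@@]2(C)C1 | intermediate
22 | 15-(tert-butyldiphenylsilyloxy)labda-8,13E-diene-2α,6β,7α-triol | O[C@H]1CC(C)(C)[C@@H]2[C@H](O)[C@@H](O)C(C)=C(CC/C(C)=C/CO[Si](c3ccccc3)(c3ccccc3)C(C)(C)C)[C@@]2(C)C1 | intermediate
23 | 2α,6β,7α-triacetoxy-15-(tert-butyldiphenylsilyloxy)labda-8,13E-diene | CC(=O)O[C@H]1CC(C)(C)[C@@H]2[C@H](OC(C)=O)[C@@H](OC(C)=O)C(C)=C(CC/C(C)=C/CO[Si](c3ccccc3)(c3ccccc3)C(C)(C)C)[C@@]2(C)C1 | intermediate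
24 | 2α,6β,7α-triacetoxylabda-8,13E-dien-15-ol, (2S,5S,6S,7S,10S) | CC(=O)O[C@H]1CC(C)(C)[C@@H]2[C@H](OC(C)=O)[C@@H](OC(C)=O)C(C)=C(CC/C(C)=C/CO)[C@@]2(C)C1 | target

**Step count**
Total steps: 17. Longest linear sequence: 17 (from geranyl acetate).

**Steps most likely to fail**

1. Step 11 (cycloaddition). The cis-fused (tether-endo, nitro-exo) transition state may compete, or the hindered diene may undergo [1,5]-hydrogen shift or the nitroalkene may polymerise before cycloaddition. The fallback changes the dienophile and the mode of activation. It sets out from aldehyde 14: Wittig reaction with (triphenylphosphoranylidene)acetaldehyde should give the (E)-trienal F1. Me2AlCl in CH2Cl2 at −78 → −20 °C should then promote the intramolecular Diels–Alder reaction of the Lewis-acid-bound enal, at low temperature and with a stronger endo (trans-fusion) preference, to the 6α-formyl adduct F2. Condensation with piperidine (cat. TsOH) gives the enamine F3, and copper-catalysed aerobic cleavage of its C=C bond (CuCl, O2, MeCN) removes the formyl carbon. The fallback comes back to the route at ketone 19.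

2. Step 7 (methylboration). The borylcupration may lose regiocontrol and deliver boron to C10, because the two alkyne carbons differ only by a remote silyloxy branch. The fallback replaces this steric and inductive bias by chelation. It sets out from alcohol 9: platinum-catalysed syn-diboration (Pt(PPh3)4, B2pin2, 80 °C) should give the (Z)-bis(boronate) F4. A hydroxyl-directed Suzuki–Miyaura methylation (MeI, Pd(OAc)2/RuPhos, KOH, THF/H2O) should react only at the C10 boronate, which the C2 alkoxide activates through a five-membered borate, giving the hydroxy alkenyl boronate F5. Silylation (TBSCl, imidazole) brings the fallback back to the route at boronate 11.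

3. Step 12 (Nef reaction). Deprotonation of the axial C6–H, flanked by two syn-axial methyl groups, may be too slow for nitronate formation, or base may move the β,γ-double bond into conjugation once the ketone is present. The fallback avoids the carbanion. It sets out from nitro compound 18: reduction with Zn/AcOH should give the 6α-amine F6. Transamination with 3,5-di-tert-butyl-1,2-benzoquinone (MeOH/THF) should give the N-aryl ketimine F7, which aqueous oxalic acid hydrolyses in the same flask. The fallback comes back to the route at ketone 19.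

Further compounds
F1 | step 11 | (2E,6S,8E,12E)-6-[(tert-butyldimethylsilyl)oxy]-14-[(tert-butyldiphenylsilyl)oxy]-4,4,8,12-tetramethyl-9-(prop-1-en-2-yl)tetradeca-2,8,12-trienal | CC(C)(C)[Si](C)(C)O[C@H](C/C(C)=C(\CC/C(C)=C/CO[Si](c1ccccc1)(c1ccccc1)C(C)(C)C)C(C)=C)CC(C)(C)/C=C/C=O
F2 | step 11 | 2α-(tert-butyldimethylsilyloxy)-15-(tert-butyldiphenylsilyloxy)-6α-formyllabda-8,13E-diene | CC(C)(C)[Si](C)(C)O[C@H]1CC(C)(C)[C@@H]2[C@@H](C=O)CC(C)=C(CC/C(C)=C/CO[Si](c3ccccc3)(c3ccccc3)C(C)(C)C)[C@@]2(C)C1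
F3 | step 11 | piperidine enamine of F2 (6-(piperidin-1-ylmethylidene) derivative, either geometry) | CC(C)(C)[Si](C)(C)O[C@H]1CC(C)(C)[C@@H]2C(=CN3CCCCC3)CC(C)=C(CC/C(C)=C/CO[Si](c3ccccc3)(c3ccccc3)C(C)(C)C)[C@@]2(C)C1
F4 | step 7 | (4R,6Z,10E)-12-[(tert-butyldiphenylsilyl)oxy]-4-hydroxy-2,2,10-trimethyl-6,7-bis(4,4,5,5-tetramethyl-1,3,2-dioxaborolan-2-yl)dodeca-6,10-dienenitrile | O[C@H](C/C(B1OC(C)(C)C(C)(C)O1)=C(\CC/C(C)=C/CO[Si](c1ccccc1)(c1ccccc1)C(C)(C)C)B1OC(C)(C)C(C)(C)O1)CC(C)(C)C#N
F5 | step 7 | (4R,6Z,10E)-12-[(tert-butyldiphenylsilyl)oxy]-4-hydroxy-2,2,6,10-tetramethyl-7-(4,4,5,5-tetramethyl-1,3,2-dioxaborolan-2-yl)dodeca-6,10-dienenitrile | O[C@H](C/C(C)=C(\CC/C(C)=C/CO[Si](c1ccccc1)(c1ccccc1)C(C)(C)C)B1OC(C)(C)C(C)(C)O1)CC(C)(C)C#N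
F6 | step 12 | 6α-amino-2α-(tert-butyldimethylsilyloxy)-15-(tert-butyldiphenylsilyloxy)labda-8,13E-diene | CC(C)(C)[Si](C)(C)O[C@H]1CC(C)(C)[C@@H]2[C@@H](N)CC(C)=C(CC/C(C)=C/CO[Si](c3ccccc3)(c3ccccc3)C(C)(C)C)[C@@]2(C)C1
F7 | step 12 | N-(3,5-di-tert-butyl-2-hydroxyphenyl) ketimine of 19 | CC(C)(C)[Si](C)(C)O[C@H]1CC(C)(C)[C@@H]2C(=Nc3cc(C(C)(C)C)cc(C(C)(C)C)c3O)CC(C)=C(CC/C(C)=C/CO[Si](c3ccccc3)(c3ccccc3)C(C)(C)C)[C@@]2(C)C1
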